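**Retrosynthetic overview**
- The target comes from acid removal of two MOM groups from the bis(5-hydroxy-4-MOM-oxy) ether. No ring is formed in the route; both benzene rings come intact from p-cresol.
- Feature: in each ring C1 bears the CH2–O link, C2/C3/C6 bear Br and C4/C5 bear OH. With bromine in place of the C5 oxygen the ring becomes a 2,3,5,6-tetrabromo-4-oxybenzyl unit with a mirror plane through C1 and C4, so the C3 and C5 bromines, both ortho to the C4 oxygen, are one and the same site.
- Key disconnection: the C5–O bond of both rings, made from C5–Br of the bis(tetrabromo-4-MOM-oxybenzyl) ether by bromine–magnesium exchange ortho to the MOM ether, borylation and peroxide oxidation.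
- The bis(tetrabromo) ether comes from Williamson coupling of the tetrabromo-4-MOM-oxybenzyl alcohol with the corresponding benzyl bromide, the alcohol being made from that bromide.
- The bromide comes from p-cresol by exhaustive ring bromination, MOM protection and benzylic bromination.

Key step: step 6

Remark on the chemistry: the target has no stereocentre and is achiral, so the request for a single enantiomer needs no stereocontrol; the SMILES is taken as the constitution to be made.

**Step 1**
Reactants: 1 p-cresol; 2 bromine
Product: 4 2,3,5,6-tetrabromo-4-methylphenol, via 2,6-dibromo-4-methylphenol 3 (not isolated)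
Conditions: Br2 (2.1 equiv), ClCH2CH2Cl, 0 °C; then Br2 (3–4 equiv), Fe powder (cat.), 60 °C, dark
Reagents that add atoms: bromine, BrBr
Why: Electrophilic aromatic bromination: the hydroxyl group directs the first two bromines to its ortho positions (3), and the Lewis acid formed from iron then drives substitution at the two remaining ring positions as in the classical perbromination of phenols and toluenes, while exclusion of light keeps the methyl group untouched.

**Step 2**
Reactants: 4 2,3,5,6-tetrabromo-4-methylphenol; 5 chloromethyl methyl ether
Product: 7 1,2,4,5-tetrabromo-3-(methoxymethoxy)-6-methylbenzene, via sodium phenoxide 6 (not isolated)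
Conditions: NaH, THF, 0 °C; then MOMCl, 0 °C → rt
Reagents that add atoms: chloromethyl methyl ether, COCCl
Why: Williamson-type O-alkylation: the acidic tetrabromophenol is converted fully into its sodium salt, which is alkylated by the highly reactive α-chloro ether despite the two flanking bromines.

**Step 3**
Reactants: 7 1,2,4,5-tetrabromo-3-(methoxymethoxy)-6-methylbenzene
Product: 8 1,2,4,5-tetrabromo-3-(bromomethyl)-6-(methoxymethoxy)benzene
Conditions: NBS (1.1 equiv), AIBN (cat.), PhCF3, 90 °C
Reagents that add atoms: N-bromosuccinimide, O=C1CCC(=O)N1Br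
Why: Wohl–Ziegler radical bromination: the methyl hydrogens are the only benzylic C–H bonds, the two ortho bromines should stop the reaction at the monobromide, and NBS consumes hydrogen bromide as it forms so that the acetal is not exposed to acid.

**Step 4**
Reactants: 8 1,2,4,5-tetrabromo-3-(bromomethyl)-6-(methoxymethoxy)benzene (half of the material)
Product: 10 [2,3,5,6-tetrabromo-4-(methoxymethoxy)phenyl]methanol, via benzyl acetate 9 (not isolated)
Conditions: KOAc, DMF, 60 °C; then MeOH, K2CO3 (cat.), rt
Reagents that add atoms: potassium acetate, CC(=O)[O-].[K+]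
Why: SN2 displacement of the benzylic bromide by acetate followed by base-catalysed transesterification with methanol frees the alcohol under conditions that leave the aryl bromides and the MOM acetal untouched and avoid the uncontrolled ether formation that direct hydroxide treatment would cause.

**Step 5**
Reactants: 10 [2,3,5,6-tetrabromo-4-(methoxymethoxy)phenyl]methanol; 8 1,2,4,5-tetrabromo-3-(bromomethyl)-6-(methoxymethoxy)benzene
Product: 12 bis[2,3,5,6-tetrabromo-4-(methoxymethoxy)benzyl] ether, via sodium alkoxide 11 (not isolated)
Conditions: NaH, THF–DMF, 0 °C; then 8, Bu4NI (cat.), 0 °C → rt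
Reagents that add atoms: none
Why: Williamson ether synthesis: the primary alkoxide displaces the benzylic bromide in an SN2 reaction whose trajectory lies perpendicular to the ring plane, so the ortho bromines hinder it little (2,6-dihalobenzyl halides are good alkylating agents), and no β-hydrogen is available for elimination.

**Step 6**
Reactants: 12 bis[2,3,5,6-tetrabromo-4-(methoxymethoxy)benzyl] ether; 13 trimethyl borate
Product: 16 bis[2,3,6-tribromo-5-hydroxy-4-(methoxymethoxy)benzyl] ether, via bis(arylmagnesium chloride) 14 (not isolated), via bis(dimethyl boronate) 15 (not isolated)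
Conditions: iPrMgCl·LiCl (2.2 equiv), THF (dilute), −40 °C; B(OMe)3 (5 equiv), −40 → 0 °C; then AcOH, 30% aq H2O2, 0 °C → rt; aq Na2S2O3
Reagents that add atoms: hydrogen peroxide, OO (the new phenol oxygen); isopropylmagnesium chloride, CC(C)[Mg]Cl, and trimethyl borate, COB(OC)OC (atoms found only in 14 and 15)
Why: Each ring of 12 should undergo one bromine–magnesium exchange at a bromine ortho to the C4 oxygen, because the carbanion developing there is stabilised inductively by the adjacent aryl oxygen and held by the MOM oxygens, whereas exchange at C2/C6 would place the metal next to the benzylic carbon; ring symmetry makes C3 and C5 the same site, and a ring that already carries magnesium is too electron-rich to exchange again with the stoichiometric reagent. The hindered arylmagnesium 14 adds to trimethyl borate and loses methoxide to give boronate 15; hydroperoxide then adds to boron and triggers a 1,2-shift of the aryl group from boron to oxygen, which forms the C5–O bond at the carbon that carried the metal, and hydrolysis of the borate ester releases the phenol. The closest known reaction type is the ortho-alkoxy-directed halogen–magnesium exchange of polybromoarenes followed by borylation and oxidative hydroxylation. No ring is closed and no stereocentre is created. The selectivities needed are site (C5/C3 over C2/C6) and one exchange per ring; they rest on the inductive and chelating effect of the MOM ether, on 1.1 equiv of reagent per ring and on −40 °C, which should also keep the ortho-bromo arylmagnesium from eliminating to an aryne. Oxidation under weakly acidic conditions avoids base-induced protodeboronation of the doubly ortho-substituted boronate and spares the MOM groups.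

**Step 7**
Reactants: 16 bis[2,3,6-tribromo-5-hydroxy-4-(methoxymethoxy)benzyl] ether
Product: 17 bis(2,3,6-tribromo-4,5-dihydroxybenzyl) ether
Conditions: 3 M aq HCl, THF, rt, under Ar
Reagents that add atoms: none
Why: Acid-catalysed acetal hydrolysis: protonation and loss of the bromophenol, a good leaving group, should cleave both MOM ethers at room temperature, while the central dibenzyl ether, flanked by electron-poor rings, should not ionise and no stereocentre is involved.

**Compound list**
1 | p-cresol (4-methylphenol) | Cc1ccc(O)cc1 | starting material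
2 | bromine | BrBr | starting material
3 | 2,6-dibromo-4-methylphenol | Cc1cc(Br)c(O)c(Br)c1 | intermediate
4 | 2,3,5,6-tetrabromo-4-methylphenol | Cc1c(Br)c(Br)c(O)c(Br)c1Br | intermediate
5 | chloromethyl methyl ether | COCCl | starting material
6 | sodium 2,3,5,6-tetrabromo-4-methylphenolate | Cc1c(Br)c(Br)c([O-])c(Br)c1Br.[Na+] | intermediate
7 | 1,2,4,5-tetrabromo-3-(methoxymethoxy)-6-methylbenzene | COCOc1c(Br)c(Br)c(C)c(Br)c1Br | intermediate
8 | 1,2,4,5-tetrabromo-3-(bromomethyl)-6-(methoxymethoxy)benzene | COCOc1c(Br)c(Br)c(CBr)c(Br)c1Br | intermediate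
9 | 2,3,5,6-tetrabromo-4-(methoxymethoxy)benzyl acetate | COCOc1c(Br)c(Br)c(COC(C)=O)c(Br)c1Br | intermediate
10 | [2,3,5,6-tetrabromo-4-(methoxymethoxy)phenyl]methanol | COCOc1c(Br)c(Br)c(CO)c(Br)c1Br | intermediate
11 | sodium [2,3,5,6-tetrabromo-4-(methoxymethoxy)phenyl]methanolate | COCOc1c(Br)c(Br)c(C[O-])c(Br)c1Br.[Na+] | intermediate
12 | bis[2,3,5,6-tetrabromo-4-(methoxymethoxy)benzyl] ether | COCOc1c(Br)c(Br)c(COCc2c(Br)c(Br)c(OCOC)c(Br)c2Br)c(Br)c1Br | intermediate
13 | trimethyl borate | COB(OC)OC | starting material
14 | bis[2,3,6-tribromo-5-(chloromagnesio)-4-(methoxymethoxy)benzyl] ether | COCOc1c([Mg]Cl)c(Br)c(COCc2c(Br)c([Mg]Cl)c(OCOC)c(Br)c2Br)c(Br)c1Br | intermediate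
15 | bis[2,3,6-tribromo-5-(dimethoxyboryl)-4-(methoxymethoxy)benzyl] ether | COCOc1c(B(OC)OC)c(Br)c(COCc2c(Br)c(B(OC)OC)c(OCOC)c(Br)c2Br)c(Br)c1Br | intermediate
16 | bis[2,3,6-tribromo-5-hydroxy-4-(methoxymethoxy)benzyl] ether | COCOc1c(O)c(Br)c(COCc2c(Br)c(O)c(OCOC)c(Br)c2Br)c(Br)c1Br | intermediate
17 | bis(2,3,6-tribromo-4,5-dihydroxybenzyl) ether | Oc1c(O)c(Br)c(COCc2c(Br)c(O)c(O)c(Br)c2Br)c(Br)c1Br | target

**Step count**
Total steps: 7. Longest linear sequence: 7 steps (1 → 4 → 7 → 8 → 10 → 12 → 16 → 17); bromide 8 is used in steps 4 and 5.

**Steps most likely to fail**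

Step 6. What may go wrong: exchange at a bromine next to the benzylic carbon through chelation by the central ether oxygen, incomplete exchange in one ring because 12 dissolves poorly at −40 °C, or loss of magnesium halide to an aryne before the hindered arylmagnesium is borylated. Fallback: the C5 oxygen is introduced on the monomer before the ether is built. It sets out from 7, whose only oxygen is the MOM ether, so that one C–Mg bond per molecule is formed in homogeneous solution and no second donor can steer the reagent. iPrMgCl·LiCl (THF, −40 °C) would give [2,4,5-tribromo-6-(methoxymethoxy)-3-methylphenyl]magnesium chloride F1, B(OMe)3 would give dimethyl [2,4,5-tribromo-6-(methoxymethoxy)-3-methylphenyl]boronate F2, and AcOH/H2O2 would give 2,4,5-tribromo-6-(methoxymethoxy)-3-methylphenol F3. MOMCl/iPr2NEt in CH2Cl2 would give 1,2,4-tribromo-5,6-bis(methoxymethoxy)-3-methylbenzene F4, and NBS/AIBN would give 1,2,4-tribromo-3-(bromomethyl)-5,6-bis(methoxymethoxy)benzene F5. Part of F5 would be taken with KOAc/DMF to 2,3,6-tribromo-4,5-bis(methoxymethoxy)benzyl acetate F6 and with K2CO3/MeOH to [2,3,6-tribromo-4,5-bis(methoxymethoxy)phenyl]methanol F7. NaH would turn F7 into sodium [2,3,6-tribromo-4,5-bis(methoxymethoxy)phenyl]methanolate F8, which with the rest of F5 would give bis[2,3,6-tribromo-4,5-bis(methoxymethoxy)benzyl] ether F9. Aqueous HCl in THF would remove the four MOM groups, and the fallback comes back to the route at 17.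

Step 3. What may go wrong: hydrogen abstraction at the O–CH2–O carbon of the MOM group, or acid-induced loss of that group, may compete with the slow abstraction from a methyl group that sits on an electron-poor ring between two bromines. Fallback: the side chain is brominated with the phenol masked as an ester, and the MOM group is put on afterwards. It sets out from 4. Ac2O/pyridine would give 2,3,5,6-tetrabromo-4-methylphenyl acetate F10, and NBS/AIBN (PhCF3, 90 °C) would give 2,3,5,6-tetrabromo-4-(bromomethyl)phenyl acetate F11. Aqueous NaOH in THF at 0 °C would cleave the aryl ester; the phenoxide would expel bromide to give the quinone methide 2,3,5,6-tetrabromo-4-methylidenecyclohexa-2,5-dien-1-one F12, and hydroxide would add to its exocyclic carbon to give, after acidification, 2,3,5,6-tetrabromo-4-(hydroxymethyl)phenol F13. K2CO3 and one equivalent of MOMCl in acetone would alkylate only the acidic phenol, and the fallback comes back to the route at 10. The part of 10 needed as the electrophile would be converted into 8 with CBr4/PPh3 (Appel reaction).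

Step 7. What may go wrong: once the C4 hydroxyl is free, acid may promote heterolysis of the benzylic C–O bond para to it and so cut the central ether, and the bromocatechol may be oxidised by air during a long aqueous acidic treatment. Fallback: non-protic MOM cleavage by silyl transfer. It sets out from 16. TMSOTf and 2,2′-bipyridyl in MeCN at 0 °C would silylate the two free phenols and convert the two aryl MOM ethers into aryl silyl ethers, the methoxymethyl unit being carried off on the bipyridyl, to give bis[2,3,6-tribromo-4,5-bis(trimethylsilyloxy)benzyl] ether F14. Addition of water would hydrolyse the four aryl silyl ethers under buffered conditions, and the fallback comes back to the route at 17.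

**Further compounds**
F1 | step 6 | [2,4,5-tribromo-6-(methoxymethoxy)-3-methylphenyl]magnesium chloride | Cc1c(Br)c(Br)c(OCOC)c([Mg]Cl)c1Br
F2 | step 6 | dimethyl [2,4,5-tribromo-6-(methoxymethoxy)-3-methylphenyl]boronate | Cc1c(Br)c(Br)c(OCOC)c(B(OC)OC)c1Br
F3 | step 6 | 2,4,5-tribromo-6-(methoxymethoxy)-3-methylphenol | Cc1c(Br)c(Br)c(OCOC)c(O)c1Br
F4 | step 6 | 1,2,4-tribromo-5,6-bis(methoxymethoxy)-3-methylbenzene | Cc1c(Br)c(Br)c(OCOC)c(OCOC)c1Br
F5 | step 6 | 1,2,4-tribromo-3-(bromomethyl)-5,6-bis(methoxymethoxy)benzene | BrCc1c(Br)c(Br)c(OCOC)c(OCOC)c1Br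
F6 | step 6 | 2,3,6-tribromo-4,5-bis(methoxymethoxy)benzyl acetate | CC(=O)OCc1c(Br)c(Br)c(OCOC)c(OCOC)c1Br
F7 | step 6 | [2,3,6-tribromo-4,5-bis(methoxymethoxy)phenyl]methanol | OCc1c(Br)c(Br)c(OCOC)c(OCOC)c1Br
F8 | step 6 | sodium [2,3,6-tribromo-4,5-bis(methoxymethoxy)phenyl]methanolate | [O-]Cc1c(Br)c(Br)c(OCOC)c(OCOC)c1Br.[Na+]
F9 | step 6 | bis[2,3,6-tribromo-4,5-bis(methoxymethoxy)benzyl] ether | COCOc1c(OCOC)c(Br)c(COCc2c(Br)c(OCOC)c(OCOC)c(Br)c2Br)c(Br)c1Br
F10 | step 3 | 2,3,5,6-tetrabromo-4-methylphenyl acetate | CC(=O)Oc1c(Br)c(Br)c(C)c(Br)c1Br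
F11 | step 3 | 2,3,5,6-tetrabromo-4-(bromomethyl)phenyl acetate | CC(=O)Oc1c(Br)c(Br)c(CBr)c(Br)c1Br
F12 | step 3 | 2,3,5,6-tetrabromo-4-methylidenecyclohexa-2,5-dien-1-one | C=C1C(Br)=C(Br)C(=O)C(Br)=C1Br
F13 | step 3 | 2,3,5,6-tetrabromo-4-(hydroxymethyl)phenol | OCc1c(Br)c(Br)c(O)c(Br)c1Br
F14 | step 7 | bis[2,3,6-tribromo-4,5-bis(trimethylsilyloxy)benzyl] ether | C[Si](C)(C)Oc1c(O[Si](C)(C)C)c(Br)c(COCc2c(Br)c(O[Si](C)(C)C)c(O[Si](C)(C)C)c(Br)c2Br)c(Br)c1Br
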